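**Retrosynthetic overview** (ring A = benzo ring of the chroman, ring B = its pyran ring, ring C = butenolide)
- The quaternary butenolide carbon C2 is cut at its exocyclic C2–CH2 bond: enantioselective phase-transfer benzylation of butenolide ester 18 (ring C) with chromanylmethyl bromide 12 (rings A and B).
- Ring C of 18 comes from an aldol–lactonisation of methyl 4-hydroxyphenylpyruvate with methyl glyoxylate (C2–C3 and O1–C5 bonds).
- Feature on which the strategy rests: in ring B the atoms O1–C8a–C4a–C4 are a latent o-quinone methide, C2 carries the gem-dimethyl group and C3 the hydroxyl. Ring B is therefore cut at C4–C3 and O1–C2 into an o-quinone methide and a 2-methylpropenyl unit whose C3 substituent is boron. Boron stands in for oxygen, gives the regiochemistry that an enol ether cannot, and is oxidised to the (R)-alcohol with retention.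
- Order of ring formation: ring B on the purchased benzoate ring A (step 3); ring C in a separate branch (step 9); union (step 11); deprotection.

Key step: step 3

Assumption: the sense of induction of the two catalyst-controlled steps (3 and 11) cannot be predicted with certainty for these substrates. The catalyst written for step 3 is the working choice and is replaced by its enantiomer if a first screen shows the opposite sense; for step 11, a first screen settles the choice of pseudo-enantiomer.

**Route**

Step 1
Reactants: 1 methyl 4-hydroxybenzoate; 2 paraformaldehyde (formaldehyde)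
Product: 4 methyl 3-formyl-4-hydroxybenzoate, via magnesium salicyl alkoxide 3 (not isolated)
Conditions: MgCl2, Et3N, (CH2O)n, MeCN, reflux; then 1 M HCl
Reagents that add atoms: none
Why: Magnesium phenoxide-directed ortho-formylation (Casnati–Skattebøl reaction): with the para position blocked, the chelated phenoxide adds formaldehyde at the ortho carbon to give alkoxide 3, a second formaldehyde accepts hydride from 3, and the chelated salicylaldehyde formed is deactivated towards a second substitution.

Step 2
Reactants: 4 methyl 3-formyl-4-hydroxybenzoate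
Product: 5 methyl 4-hydroxy-3-(hydroxymethyl)benzoate
Conditions: NaBH4, MeOH/THF, 0 °C
Reagents that add atoms: none
Why: Chemoselective borohydride reduction of the aldehyde; the aryl methyl ester is inert to NaBH4 at 0 °C.

Step 3
Reactants: 5 methyl 4-hydroxy-3-(hydroxymethyl)benzoate; 6 2-methylprop-1-enylboronic acid pinacol ester
Product: 8 methyl (R)-2,2-dimethyl-3-(4,4,5,5-tetramethyl-1,3,2-dioxaborolan-2-yl)chroman-6-carboxylate, via o-quinone methide 7 (not isolated)
Conditions: (R)-3,3'-bis(2,4,6-triisopropylphenyl)-1,1'-binaphthyl-2,2'-diyl N-triflylphosphoramide (10 mol%), 6 (3 equiv), 5 Å MS, PhCF3/CH2Cl2, 35 °C, slow addition of 5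
Reagents that add atoms: none
Why: Proposed new method: the strong chiral acid ionises the benzylic alcohol of 5 to o-quinone methide 7 and stays bound to its oxygen (hydrogen bond or contact ion pair); the boron-bearing carbon of 6 attacks the exocyclic CH2 (the electrophilic terminus of both the enone and the para-ester dienoate), and the positive charge building on the CMe2 carbon is captured by the quinone methide oxygen in the same asynchronous event, forming C4–C3 and O1–C2. The closest known reaction types are Brønsted acid-catalysed inverse-electron-demand oxa-[4+2] cycloadditions of in situ generated o-quinone methides with styrenes, enamides and trisubstituted alkenes, and cycloadditions in which alkenylboronic esters act as 2π partners with the C–B bond kept; their combination, with enantiocontrol at a boron-bearing carbon, has not been shown. The pyran ring (O1, C2, C3, C4, C4a, C8a) closes in a suprafacial [4+2] mode, which in the stepwise limit is six-membered capture of a tertiary β-boryl cation by the phenolic oxygen. C3 is the only new stereocentre and is controlled by the catalyst alone: the 2,4,6-triisopropylphenyl walls around the bound quinone methide must tell Bpin from H on the attacking carbon, so that one enantiotopic face of 6 is presented. The step needs regio-, chemo- and enantioselectivity: regiochemistry is secured by the gem-dimethyl terminus (tertiary cation assisted by C–B hyperconjugation, whereas an enol ether would place oxygen at C2), retention of boron by the robust pinacol ester and the weakly nucleophilic counter-anion under anhydrous conditions, and suppression of quinone methide self-condensation by the ester, which makes the phenol ring of 5 a poor nucleophile and 7 a better electrophile.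

Step 4
Reactants: 8 methyl (R)-2,2-dimethyl-3-(4,4,5,5-tetramethyl-1,3,2-dioxaborolan-2-yl)chroman-6-carboxylate
Product: 9 methyl (R)-3-hydroxy-2,2-dimethylchroman-6-carboxylate
Conditions: NaBO3·4H2O, THF/H2O (1:1), rt
Reagents that add atoms: sodium perborate tetrahydrate, [Na+].[Na+].O[B-]1(O)OO[B-](O)(O)OO1
Why: Oxidation of the secondary alkylboronate through its peroxoborate ate complex, whose 1,2-shift of C3 from boron to oxygen proceeds with retention, so the (R) configuration passes from C–B to C–O; mildly basic perborate spares the methyl ester and the shift should outrun β-elimination of the C2 aryloxy group.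

Step 5
Reactants: 9 methyl (R)-3-hydroxy-2,2-dimethylchroman-6-carboxylate
Product: 10 methyl (R)-3-(tert-butyldimethylsilyloxy)-2,2-dimethylchroman-6-carboxylate
Conditions: TBSOTf, 2,6-lutidine, CH2Cl2, 0 °C to rt
Reagents that add atoms: tert-butyldimethylsilyl triflate (TBSOTf), CC(C)(C)[Si](C)(C)OS(=O)(=O)C(F)(F)F
Why: Silylation of the hindered secondary alcohol (next to the quaternary C2) with the silyl triflate; the TBS ether masks the hydroxyl during hydride reduction, bromination and the basic alkylation.

Step 6
Reactants: 10 methyl (R)-3-(tert-butyldimethylsilyloxy)-2,2-dimethylchroman-6-carboxylate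
Product: 11 [(3R)-3-(tert-butyldimethylsilyloxy)-2,2-dimethylchroman-6-yl]methanol
Conditions: LiAlH4, THF, 0 °C; then H2O
Reagents that add atoms: none
Why: Hydride reduction of the aryl ester to the benzylic alcohol; the silyl ether and the aryl ether are inert.

Step 7
Reactants: 11 [(3R)-3-(tert-butyldimethylsilyloxy)-2,2-dimethylchroman-6-yl]methanol
Product: 12 (3R)-6-(bromomethyl)-3-(tert-butyldimethylsilyloxy)-2,2-dimethylchroman
Conditions: CBr4, PPh3, CH2Cl2, 0 °C; used without storage
Reagents that add atoms: carbon tetrabromide, BrC(Br)(Br)Br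
Why: Appel bromination of the primary benzylic alcohol under near-neutral conditions that the TBS ether tolerates; the para-alkoxybenzylic bromide is reactive and is taken on directly.

Step 8
Reactants: 13 4-hydroxyphenylpyruvic acid
Product: 14 methyl 3-(4-hydroxyphenyl)-2-oxopropanoate (largely as its enol)
Conditions: DBU (1.0 equiv), MeI (1.1 equiv), DMF, 0 °C to rt
Reagents that add atoms: iodomethane, CI
Why: Chemoselective O-alkylation of the carboxylate: one equivalent of DBU deprotonates only the α-keto acid, so the phenol and the enol stay free.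

Step 9
Reactants: 14 methyl 3-(4-hydroxyphenyl)-2-oxopropanoate; 15 methyl glyoxylate
Product: 17 methyl 4-hydroxy-3-(4-hydroxyphenyl)-5-oxo-2,5-dihydrofuran-2-carboxylate (racemic), via aldol adduct 16 (not isolated)
Conditions: 15 (2 equiv, freshly depolymerised), Et3N, THF, 0 °C to rt; then 1 M HCl
Reagents that add atoms: none
Why: Base-mediated cross-aldol addition of the arylpyruvate enolate to the far more electrophilic glyoxylate aldehyde, then 5-exo-trig lactonisation of the new hydroxyl onto the pyruvate ester and enolisation (isotetronic acid synthesis); C2 forms racemic, which is immaterial because it is deprotonated in step 11.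

Step 10
Reactants: 17 methyl 4-hydroxy-3-(4-hydroxyphenyl)-5-oxo-2,5-dihydrofuran-2-carboxylate
Product: 18 methyl 4-(benzyloxy)-3-[4-(benzyloxy)phenyl]-5-oxo-2,5-dihydrofuran-2-carboxylate (racemic)
Conditions: BnBr (2.0 equiv), K2CO3, acetone, rt
Reagents that add atoms: benzyl bromide, BrCc1ccccc1
Why: Williamson O-benzylation of the two acidic hydroxyls (enol and phenol); benzyl bromide is held at two equivalents so that the less acidic C2–H of 18 is not alkylated.

Step 11
Reactants: 18 methyl 4-(benzyloxy)-3-[4-(benzyloxy)phenyl]-5-oxo-2,5-dihydrofuran-2-carboxylate; 12 (3R)-6-(bromomethyl)-3-(tert-butyldimethylsilyloxy)-2,2-dimethylchroman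
Product: 19 methyl (2R)-4-(benzyloxy)-3-[4-(benzyloxy)phenyl]-2-{[(3R)-3-(tert-butyldimethylsilyloxy)-2,2-dimethylchroman-6-yl]methyl}-5-oxo-2,5-dihydrofuran-2-carboxylate
Conditions: O-allyl-N-(9-anthracenylmethyl)cinchoninium or -cinchonidinium bromide (10 mol%; the pseudo-enantiomer that gives 19), Cs2CO3 (solid), toluene, −20 °C
Reagents that add atoms: none
Why: Asymmetric phase-transfer alkylation: solid Cs2CO3 generates the 2-oxidofuran (dienolate) of 18, which as a tight ion pair with the chiral ammonium cation is benzylated at C2 (activated by the ester and the vinylogous lactone carbonyl, with C4 blocked by its benzyloxy group), the cation shielding one face so that the (R) quaternary centre forms; the remote (3R) chroman centre is untouched.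

Step 12
Reactants: 19 methyl (2R)-4-(benzyloxy)-3-[4-(benzyloxy)phenyl]-2-{[(3R)-3-(tert-butyldimethylsilyloxy)-2,2-dimethylchroman-6-yl]methyl}-5-oxo-2,5-dihydrofuran-2-carboxylate
Product: 20 methyl (2R)-4-(benzyloxy)-3-[4-(benzyloxy)phenyl]-2-{[(3R)-3-hydroxy-2,2-dimethylchroman-6-yl]methyl}-5-oxo-2,5-dihydrofuran-2-carboxylate
Conditions: HF·pyridine, THF/pyridine, 0 °C to rt
Reagents that add atoms: none
Why: Fluoride-mediated cleavage of the silyl ether under buffered, weakly acidic conditions that leave the lactone, the methyl ester and the benzyl ethers intact.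

Step 13
Reactants: 20 methyl (2R)-4-(benzyloxy)-3-[4-(benzyloxy)phenyl]-2-{[(3R)-3-hydroxy-2,2-dimethylchroman-6-yl]methyl}-5-oxo-2,5-dihydrofuran-2-carboxylate
Product: 21 methyl (2R)-4-hydroxy-2-{[(3R)-3-hydroxy-2,2-dimethylchroman-6-yl]methyl}-3-(4-hydroxyphenyl)-5-oxo-2,5-dihydrofuran-2-carboxylate
Conditions: H2 (1 atm), 10% Pd/C, EtOAc, rt
Reagents that add atoms: none
Why: Hydrogenolysis of the aryl and enol benzyl ethers over Pd/C; the tetrasubstituted conjugated butenolide alkene and the hindered quaternary C–O bond should not be reduced at 1 atm.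

**Compound list**

1 | methyl 4-hydroxybenzoate | COC(=O)c1ccc(O)cc1 | starting material
2 | paraformaldehyde (formaldehyde) | C=O | starting material
3 | magnesium salt of methyl 4-hydroxy-3-(hydroxymethyl)benzoate (magnesium salicyl alkoxide, not isolated) | COC(=O)c1ccc([O-])c(C[O-])c1.[Mg+2] | intermediate
4 | methyl 3-formyl-4-hydroxybenzoate | COC(=O)c1ccc(O)c(C=O)c1 | intermediate
5 | methyl 4-hydroxy-3-(hydroxymethyl)benzoate | COC(=O)c1ccc(O)c(CO)c1 | intermediate
6 | 2-methylprop-1-enylboronic acid pinacol ester | CC(C)=CB1OC(C)(C)C(C)(C)O1 | starting material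
7 | methyl 3-methylidene-4-oxocyclohexa-1,5-diene-1-carboxylate (o-quinone methide, not isolated) | COC(=O)C1=CC(=C)C(=O)C=C1 | intermediate
8 | methyl (R)-2,2-dimethyl-3-(4,4,5,5-tetramethyl-1,3,2-dioxaborolan-2-yl)chroman-6-carboxylate | COC(=O)c1ccc2c(c1)C[C@@H](B1OC(C)(C)C(C)(C)O1)C(C)(C)O2 | intermediate
9 | methyl (R)-3-hydroxy-2,2-dimethylchroman-6-carboxylate | COC(=O)c1ccc2c(c1)C[C@@H](O)C(C)(C)O2 | intermediate
10 | methyl (R)-3-(tert-butyldimethylsilyloxy)-2,2-dimethylchroman-6-carboxylate | COC(=O)c1ccc2c(c1)C[C@@H](O[Si](C)(C)C(C)(C)C)C(C)(C)O2 | intermediate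
11 | [(3R)-3-(tert-butyldimethylsilyloxy)-2,2-dimethylchroman-6-yl]methanol | OCc1ccc2c(c1)C[C@@H](O[Si](C)(C)C(C)(C)C)C(C)(C)O2 | intermediate
12 | (3R)-6-(bromomethyl)-3-(tert-butyldimethylsilyloxy)-2,2-dimethylchroman | BrCc1ccc2c(c1)C[C@@H](O[Si](C)(C)C(C)(C)C)C(C)(C)O2 | intermediate
13 | 4-hydroxyphenylpyruvic acid | O=C(O)C(=O)Cc1ccc(O)cc1 | starting material
14 | methyl 3-(4-hydroxyphenyl)-2-oxopropanoate | COC(=O)C(=O)Cc1ccc(O)cc1 | intermediate
15 | methyl glyoxylate | COC(=O)C=O | starting material
16 | dimethyl 2-hydroxy-3-(4-hydroxyphenyl)-4-oxopentanedioate (aldol adduct, not isolated) | COC(=O)C(O)C(c1ccc(O)cc1)C(=O)C(=O)OC | intermediate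
17 | methyl 4-hydroxy-3-(4-hydroxyphenyl)-5-oxo-2,5-dihydrofuran-2-carboxylate (racemic) | COC(=O)C1OC(=O)C(O)=C1c1ccc(O)cc1 | intermediate
18 | methyl 4-(benzyloxy)-3-[4-(benzyloxy)phenyl]-5-oxo-2,5-dihydrofuran-2-carboxylate (racemic) | COC(=O)C1OC(=O)C(OCc2ccccc2)=C1c1ccc(OCc2ccccc2)cc1 | intermediate
19 | methyl (2R)-4-(benzyloxy)-3-[4-(benzyloxy)phenyl]-2-{[(3R)-3-(tert-butyldimethylsilyloxy)-2,2-dimethylchroman-6-yl]methyl}-5-oxo-2,5-dihydrofuran-2-carboxylate | COC(=O)[C@]1(Cc2ccc3c(c2)C[C@@H](O[Si](C)(C)C(C)(C)C)C(C)(C)O3)OC(=O)C(OCc2ccccc2)=C1c1ccc(OCc2ccccc2)cc1 | intermediate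
20 | methyl (2R)-4-(benzyloxy)-3-[4-(benzyloxy)phenyl]-2-{[(3R)-3-hydroxy-2,2-dimethylchroman-6-yl]methyl}-5-oxo-2,5-dihydrofuran-2-carboxylate | COC(=O)[C@]1(Cc2ccc3c(c2)C[C@@H](O)C(C)(C)O3)OC(=O)C(OCc2ccccc2)=C1c1ccc(OCc2ccccc2)cc1 | intermediate
21 | methyl (2R)-4-hydroxy-2-{[(3R)-3-hydroxy-2,2-dimethylchroman-6-yl]methyl}-3-(4-hydroxyphenyl)-5-oxo-2,5-dihydrofuran-2-carboxylate | COC(=O)[C@]1(Cc2ccc3c(c2)C[C@@H](O)C(C)(C)O3)OC(=O)C(O)=C1c1ccc(O)cc1 | target

**Step count and risks**

Total step count: 13. Longest linear sequence: 10 steps (steps 1–7, then 11–13) from methyl 4-hydroxybenzoate; the butenolide branch (steps 8–10) joins at step 11.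

Steps most likely to fail:

1. Step 3 (proposed new method). Facial selectivity may be poor because the alkenylboronate offers the catalyst no hydrogen-bonding anchor. Boron may also be lost by β-elimination from the developing β-boryl cation, or from the cycloadduct under acid, so that ortho-prenylation takes the place of ring closure. The quinone methide may self-condense before it meets the weakly nucleophilic alkene. Fallback by known chemistry, setting out from 1 and returning at 9:
   - O-alkylation of 1 with 3-chloro-3-methylbut-1-yne (K2CO3, KI, CuI cat., acetone, reflux) gives methyl 4-[(2-methylbut-3-yn-2-yl)oxy]benzoate F1.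
   - Thermal aromatic propargyl Claisen rearrangement, [1,5]-hydrogen shift and oxa-6π electrocyclisation (N,N-diethylaniline, 190 °C) give methyl 2,2-dimethyl-2H-chromene-6-carboxylate F2.
   - Jacobsen epoxidation with (R,R)-N,N'-bis(3,5-di-tert-butylsalicylidene)-1,2-cyclohexanediaminomanganese chloride [(R,R)-(salen)MnCl], aqueous NaOCl and 4-phenylpyridine N-oxide in CH2Cl2 at 0 °C is expected to give methyl (3R,4R)-3,4-epoxy-2,2-dimethylchroman-6-carboxylate F3.
   - Regioselective hydrogenolysis of the benzylic C4–O bond (H2, Pd/C, EtOAc) leaves the C3 configuration untouched and gives 9, from which steps 5–13 follow unchanged.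

2. Step 11. Face discrimination on the fully substituted dienolate may be insufficient, and O-alkylation or alkylation at C4 may compete with the wanted attack at C2. Fallback, setting out from 18 and 12 and returning at 19: the alkylation is run without a chiral catalyst (Cs2CO3, Bu4NBr, DMF, 0 °C), so that stereocontrol is replaced by separation. Because the chroman centre of 12 is already (R), the two products are diastereomers, 19 and its C2 epimer methyl (2S)-4-(benzyloxy)-3-[4-(benzyloxy)phenyl]-2-{[(3R)-3-(tert-butyldimethylsilyloxy)-2,2-dimethylchroman-6-yl]methyl}-5-oxo-2,5-dihydrofuran-2-carboxylate F4. They are separated by preparative HPLC, and 19 is carried into step 12.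

3. Step 9. Self-condensation of the arylpyruvate, or hydroxyalkylation of the phenoxide by the glyoxylate, may overtake the cross-aldol addition. Fallback, setting out from 14 and returning at 17: bis-silylation (TMSCl, Et3N, THF) gives methyl (Z)-2-(trimethylsilyloxy)-3-[4-(trimethylsilyloxy)phenyl]prop-2-enoate F5, which is the only nucleophile in a Mukaiyama aldol addition to 15 (BF3·OEt2, CH2Cl2, −78 °C). Acidic work-up (HCl, MeOH/THF) removes both silyl groups to release aldol adduct 16, which lactonises to 17.

Further compounds
F1 | step 3 | methyl 4-[(2-methylbut-3-yn-2-yl)oxy]benzoate | COC(=O)c1ccc(OC(C)(C)C#C)cc1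
F2 | step 3 | methyl 2,2-dimethyl-2H-chromene-6-carboxylate | COC(=O)c1ccc2c(c1)C=CC(C)(C)O2
F3 | step 3 | methyl (3R,4R)-3,4-epoxy-2,2-dimethylchroman-6-carboxylate | COC(=O)c1ccc2c(c1)[C@H]1O[C@H]1C(C)(C)O2
F4 | step 11 | methyl (2S)-4-(benzyloxy)-3-[4-(benzyloxy)phenyl]-2-{[(3R)-3-(tert-butyldimethylsilyloxy)-2,2-dimethylchroman-6-yl]methyl}-5-oxo-2,5-dihydrofuran-2-carboxylate | COC(=O)[C@@]1(Cc2ccc3c(c2)C[C@@H](O[Si](C)(C)C(C)(C)C)C(C)(C)O3)OC(=O)C(OCc2ccccc2)=C1c1ccc(OCc2ccccc2)cc1
F5 | step 9 | methyl (Z)-2-(trimethylsilyloxy)-3-[4-(trimethylsilyloxy)phenyl]prop-2-enoate | COC(=O)/C(O[Si](C)(C)C)=C/c1ccc(O[Si](C)(C)C)cc1
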